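**Retrosynthetic overview**
1. The target has one ring, a 2-methoxy-4H-pyran-4-one (O1, C2–C6). The plan rests on its C5=C6 double bond: C6 bears O1 and the C11 side chain, C5 bears an ethyl group. This is the pattern left when an oxygen nucleophile and an electrophile add across a C5≡C6 alkyne.
2. The C5–ethyl bond is cut first (Negishi coupling of a C5 iodide). The C5 iodide and O1–C6 are then cut together, by an iodonium-induced 6-endo-dig closure of an acyclic methyl 2-ethyl-3-oxo-4-ynoate whose ester OMe ends up as the 2-OMe group.
3. The ynone keto ester is cut at C3–C4: Reformatsky addition of methyl 2-bromobutanoate to a C14 ynal, then oxidation.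
4. The ynal comes from dec-1-yne and (S)-propylene oxide (source of the only stereocentre) by epoxide opening, alkyne zipper, formylation and acetylation.
5. Ring order: the single pyranone ring is formed in step 7, one step before the end.

Key step: step 7

Remark: ring locants are O1, C2 (OMe), C3 (Et), C4 (C=O), C5, C6 (side chain). With nine methylenes between alkyne and carbinol carbon, the cyclisation precursor is a hexadec-4-ynoate with the stereocentre at C15. Methyl 2-bromobutanoate is used as the racemate because the centres it creates are erased later.

**Step 1**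
Reactants: 1 dec-1-yne, 2 (S)-propylene oxide
Product: 4 (2S)-tridec-4-yn-2-ol, via dec-1-ynyllithium 3 (not isolated)
Conditions: n-BuLi, THF, −78 °C; then 2, DMPU, −78 °C → rt; H2O
Reagents that add atoms: n-butyllithium, [Li]CCCC (lithium of 3 only; 4 holds atoms of 1 and 2 alone)
Why: Alkynyllithium opening of a terminal epoxide is an SN2 reaction at the unsubstituted ring carbon (DMPU loosens the lithium aggregate), so the C–O bond at the stereocentre of 2 is never broken and its (S) configuration becomes that of C2 in 4.

**Step 2**
Reactants: 4 (2S)-tridec-4-yn-2-ol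
Product: 6 (2S)-tridec-12-yn-2-ol, via dipotassium alkoxide acetylide 5 (not isolated)
Conditions: KH, H2N(CH2)3NH2, rt; then 4, 0 °C → rt; H2O, 0 °C
Reagents that add atoms: potassium hydride, [H-].[K+] (potassium of 5 only)
Why: In the alkyne zipper reaction KNH(CH2)3NH2 shifts the triple bond through propargyl–allenyl proton transfers along the unbranched chain until the terminal acetylide 5 forms irreversibly, while the carbinol carbon blocks the other direction and, as its alkoxide, resists deprotonation, so the (S) centre should be retained.

**Step 3**
Reactants: 6 (2S)-tridec-12-yn-2-ol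
Product: 8 (13S)-13-hydroxytetradec-2-ynal, via dilithio alkoxide acetylide 7 (not isolated)
Conditions: n-BuLi (2.1 equiv), THF, −78 → −40 °C; DMF, −40 °C → rt; inverse quench into aq. KH2PO4/MTBE, 0 °C
Reagents that add atoms: N,N-dimethylformamide, CN(C)C=O (formyl carbon and oxygen); n-butyllithium, [Li]CCCC (lithium of 7 only)
Why: Formylation of an alkynyllithium with DMF is a standard route to ynals, the lithium alkoxide end of 7 does not react with DMF, and the inverse quench into phosphate buffer keeps the released dimethylamine protonated so that it cannot add to the triple bond of 8.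

**Step 4**
Reactants: 8 (13S)-13-hydroxytetradec-2-ynal
Product: 9 (2S)-14-oxotetradec-12-yn-2-yl acetate
Conditions: AcCl, 2,4,6-collidine, CH2Cl2, 0 °C → rt
Reagents that add atoms: acetyl chloride, CC(=O)Cl
Why: O-acylation of a secondary alcohol with an acyl chloride and a hindered pyridine base needs no nucleophilic catalyst that could add to the β-carbon of the ynal, and since only the O–H bond reacts the (S) centre is unchanged.

**Step 5**
Reactants: 9 (2S)-14-oxotetradec-12-yn-2-yl acetate, 10 methyl 2-bromobutanoate (racemic)
Product: 12 methyl (15S)-15-acetoxy-2-ethyl-3-hydroxyhexadec-4-ynoate (mixture of C2/C3 diastereomers), via bromozinc ester enolate 11 (not isolated)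
Conditions: 10, activated Zn dust, THF, 40 °C; then 9, 0 °C → rt; cold 1 M HCl
Reagents that add atoms: zinc, [Zn] (zinc of 11 only)
Why: In the Reformatsky reaction the preformed zinc enolate 11 adds 1,2 to the aldehyde but is too mild to attack the acetate or the methyl ester, and the two new stereocentres (C2 and C3) are left uncontrolled on purpose because steps 6 and 7 erase both.

**Step 6**
Reactants: 12 methyl (15S)-15-acetoxy-2-ethyl-3-hydroxyhexadec-4-ynoate
Product: 13 methyl (15S)-15-acetoxy-2-ethyl-3-oxohexadec-4-ynoate (epimers at the enolisable C2)
Conditions: Dess–Martin periodinane, CH2Cl2, 0 °C → rt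
Reagents that add atoms: none
Why: Dess–Martin oxidation turns the secondary propargylic alcohol into the ynone under nearly neutral, non-nucleophilic conditions, so neither conjugate addition nor premature cyclisation of the 3-oxo-4-ynoate is expected and the acetate is untouched.

**Step 7**
Reactants: 13 methyl (15S)-15-acetoxy-2-ethyl-3-oxohexadec-4-ynoate
Product: 15 6-[(10S)-10-acetoxyundecyl]-3-ethyl-5-iodo-2-methoxy-4H-pyran-4-one, via cyclic dialkoxycarbenium chloride 14 (not isolated)
Conditions: ICl (1.2 equiv), 2,6-di-tert-butyl-4-methylpyridine (1.5 equiv), CH2Cl2, −78 → −20 °C, dark; aq. Na2S2O3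
Reagents that add atoms: iodine monochloride, ClI (iodine at C5; chloride of 14)
Why: Proposed new method: ICl polarises the triple bond of 13 (the future ring atoms C5 and C6) as an iodonium π-complex, and the ester carbonyl oxygen attacks anti at the chain-bearing alkyne carbon, so that the O1–C6 bond and the carbon–iodine bond at C5 form together in a 6-endo-dig closure of the only ring and give the cyclic dialkoxycarbenium ion 14. The C3–H of 14 lies between the cationic C2 and the C4 ketone and is lost at once to the hindered pyridine, which leaves the neutral 2-methoxy-4-pyranone 15 with the former ester methyl group serving as the 2-methoxy group. The closest known reaction types are the ICl cyclisation of 2-methoxyaryl alkynyl ketones to 3-iodochromones, the iodolactonisation of alkynyl esters and the gold-catalysed 6-endo closure of 3-oxo-4-ynoates; new here is the iodonium trigger on an acyclic keto ester with retention of the O-methyl group. The step needs 6-endo attack at C6 instead of 5-exo attack at C5, and the ynone secures this because positive charge can develop only on the alkyl-substituted carbon remote from the carbonyl group, which also places iodine on C5. It further needs proton loss from 14 to outrun chloride attack on the O-methyl group and alkyne activation to win over iodination of C3: the first is secured by the low temperature and by the base, which keeps HCl from reprotonating 15, the second by the low enol content of the 2-ethyl keto ester and by the fact that a tertiary C3 iodide of a 1,3-dicarbonyl compound hands its iodine back to chloride and so re-forms ICl. No stereocentre is created, the epimeric C2 of 13 becomes the planar C3 of the ring, and the remote (S)-acetate is a bystander.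

**Step 8**
Reactants: 15 6-[(10S)-10-acetoxyundecyl]-3-ethyl-5-iodo-2-methoxy-4H-pyran-4-one
Product: 16 6-[(10S)-10-acetoxyundecyl]-3,5-diethyl-2-methoxy-4H-pyran-4-one (target)
Conditions: Et2Zn (1.5 equiv), PdCl2(dppf) (5 mol %), THF, 50 °C
Reagents that add atoms: diethylzinc, CC[Zn]CC
Why: In the Negishi coupling zerovalent palladium (formed from PdCl2(dppf) and Et2Zn) inserts into the carbon–iodine bond at C5, ethyl is transferred from zinc, and the wide bite angle of dppf speeds reductive elimination ahead of β-hydride elimination, while Et2Zn leaves the acetate and the vinylogous carbonate of the ring alone.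

**Compound list**
1 | dec-1-yne | C#CCCCCCCCC | starting material
2 | (S)-propylene oxide, (2S)-2-methyloxirane | C[C@H]1CO1 | starting material
3 | dec-1-ynyllithium | [Li]C#CCCCCCCCC | intermediate
4 | (2S)-tridec-4-yn-2-ol | CCCCCCCCC#CC[C@H](C)O | intermediate
5 | dipotassium salt of (2S)-tridec-12-yn-2-ol (alkoxide and terminal acetylide) | [C-]#CCCCCCCCCC[C@H](C)[O-].[K+].[K+] | intermediate
6 | (2S)-tridec-12-yn-2-ol | C#CCCCCCCCCC[C@H](C)O | intermediate
7 | dilithio derivative of (2S)-tridec-12-yn-2-ol (alkoxide and acetylide) | [Li]C#CCCCCCCCCC[C@H](C)O[Li] | intermediate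
8 | (13S)-13-hydroxytetradec-2-ynal | O=CC#CCCCCCCCCC[C@H](C)O | intermediate
9 | (2S)-14-oxotetradec-12-yn-2-yl acetate | O=CC#CCCCCCCCCC[C@H](C)OC(C)=O | intermediate
10 | methyl 2-bromobutanoate (racemic) | CCC(Br)C(=O)OC | starting material
11 | bromozinc enolate of methyl butanoate, BrZnCH(Et)CO2Me | CCC([Zn]Br)C(=O)OC | intermediate
12 | methyl (15S)-15-acetoxy-2-ethyl-3-hydroxyhexadec-4-ynoate (C2/C3 diastereomers) | CCC(C(=O)OC)C(O)C#CCCCCCCCCC[C@H](C)OC(C)=O | intermediate
13 | methyl (15S)-15-acetoxy-2-ethyl-3-oxohexadec-4-ynoate (C2 epimers) | CCC(C(=O)OC)C(=O)C#CCCCCCCCCC[C@H](C)OC(C)=O | intermediate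
14 | 6-[(10S)-10-acetoxyundecyl]-3-ethyl-5-iodo-2-methoxy-4-oxo-3,4-dihydropyrylium chloride | CCC1C(=O)C(I)=C(CCCCCCCCC[C@H](C)OC(C)=O)[O+]=C1OC.[Cl-] | intermediate
15 | 6-[(10S)-10-acetoxyundecyl]-3-ethyl-5-iodo-2-methoxy-4H-pyran-4-one | CCc1c(OC)oc(CCCCCCCCC[C@H](C)OC(C)=O)c(I)c1=O | intermediate
16 | 6-[(10S)-10-acetoxyundecyl]-3,5-diethyl-2-methoxy-4H-pyran-4-one | CCc1c(CCCCCCCCC[C@H](C)OC(C)=O)oc(OC)c(CC)c1=O | target

**Total step count:** 8. **Longest linear sequence:** 8 steps (from 1 or 2 to 16).

**Steps most likely to fail**

Step 7. Halogenation at the enolisable C3 or plain addition of ICl across the triple bond may outrun ring closure. Chloride may also strip the O-methyl group from the cationic intermediate. The fallback separates ring closure from halogenation and uses known chemistry. Setting out from 13, catalytic Ph3PAuNTf2 in CH2Cl2 at rt brings about the known gold-catalysed 6-endo-dig cycloisomerisation of a 3-oxo-4-ynoate. This gives 6-[(10S)-10-acetoxyundecyl]-3-ethyl-2-methoxy-4H-pyran-4-one F1. Electrophilic iodination of its only free ring position C5 with N-iodosuccinimide and catalytic CF3CO2H in MeCN comes back to the route at 15.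

Step 8. β-Hydride elimination from the ethylpalladium intermediate, or iodine–zinc exchange at the electron-poor C5, may remove the iodine without forming the carbon–carbon bond. The fallback uses an sp2 partner with no β-hydrogen. Setting out from 15, Stille coupling with tributyl(vinyl)stannane (Pd(PPh3)4, CuI, DMF, 50 °C) gives 6-[(10S)-10-acetoxyundecyl]-5-ethenyl-3-ethyl-2-methoxy-4H-pyran-4-one F2. Hydrogenation of the monosubstituted alkene over RhCl(PPh3)3 (H2, 1 atm, benzene/EtOH) leaves the tetrasubstituted ring double bonds alone and comes back to the route at 16.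

Step 4. Conjugate attack of base or chloride on the electron-poor triple bond, or oligomerisation of the ynal, may compete with acylation. The fallback masks the aldehyde first. Setting out from 8, HC(OEt)3 with catalytic p-TsOH in EtOH gives (2S)-14,14-diethoxytetradec-12-yn-2-ol F3. Standard acetylation (Ac2O, pyridine, DMAP, CH2Cl2) gives (2S)-14,14-diethoxytetradec-12-yn-2-yl acetate F4. Mild acetal hydrolysis (aq. CF3CO2H, CH2Cl2, 0 °C) comes back to the route at 9.

**Further compounds**
F1 | step 7 | 6-[(10S)-10-acetoxyundecyl]-3-ethyl-2-methoxy-4H-pyran-4-one | CCc1c(OC)oc(CCCCCCCCC[C@H](C)OC(C)=O)cc1=O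
F2 | step 8 | 6-[(10S)-10-acetoxyundecyl]-5-ethenyl-3-ethyl-2-methoxy-4H-pyran-4-one | CCc1c(OC)oc(CCCCCCCCC[C@H](C)OC(C)=O)c(C=C)c1=O
F3 | step 4 | (2S)-14,14-diethoxytetradec-12-yn-2-ol | CCOC(OCC)C#CCCCCCCCCC[C@H](C)O
F4 | step 4 | (2S)-14,14-diethoxytetradec-12-yn-2-yl acetate | CCOC(OCC)C#CCCCCCCCCC[C@H](C)OC(C)=O
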